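Count the X that E has yielded by the end of a run, not the E charged.

| flask | G | E | time | remark |
|---|---|---|---|---|
| theta | 0.020 M | 1.80 equiv (fed, over 8.00 h) | 10 h | a stirred flask in which E is dosed at a steady rate over 8.00 h without added volume, worked up at 10 h |
| epsilon | 0.020 M | 1.80 equiv |  | a single well-mixed tank run continuously and read at steady state, 100 h in it on average |
| delta | 0.020 M | 1.80 equiv |  | one stirred flow tank at steady state, fed with the mixture as stated, mean residence time 10 h |
| eta | 0.020 M | 1.80 equiv | 10 h | a closed flask charged with all of it at once and left for 10 h |

- order of the set-ups by the amount of J.X at the outlet or at the end, in percent of the G put in, highest first (theta / epsilon / delta / eta)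
- amount of J.X at the outlet or at the end, in percent of the G put in, theta
- amount of J.X at the outlet or at the end, in percent of the G put in, epsilon
- amount of J.X at the outlet or at the end, in percent of the G put in, delta
- amount of J.X at the outlet or at the end, in percent of the G put in, eta

    G → J (k1 = 0.340 h⁻¹)
    E → X (k2 = 0.0211 h⁻¹)
    J + X → J.X (k3 = 46.5 M⁻¹ h⁻¹)
    G ⇌ Q (K4 = 1.22, k4 = 0.571 h⁻¹)

G gives J, E gives X by itself, and each J.X takes one J and one X. The charge is 1.80 equiv of E, above the one equivalent that G can use, yet the closed flask eta has made X for about 0.342 equiv by 10 h. Both figures hold, because the half-life of E by step 2 alone is 33 h, longer than the 10 h of the run.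

My reckoning works in powers of ten. At 0.0211 h⁻¹, E falls one power of ten in 109 h, the E decade. In eta, 10 h is 0.0917 of a decade, so 81.0% of the E remains, and the rest is that X ceiling. The tank delta, at 10 h mean residence time, keeps E at its outlet level, which gives a lower ceiling of 0.314 equiv. In the dosed flask theta, E is on average 6.00 h old at the end, so its ceiling is about 0.214 equiv. The tank epsilon reaches 1.22 equiv, above one equivalent, so there G becomes the limiting reagent. My order is therefore epsilon, eta, delta, theta.

The forecast gives epsilon > eta > delta > theta, with 15.7% for theta, 90.8% for epsilon, 24.5% for delta and 27.5% for eta, holding that “dosing comes last because E arrives late”. The simulation gives epsilon > eta > delta > theta, with 15.6% for theta, 90.8% for epsilon, 24.5% for delta and 27.3% for eta.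

In eta at 10 h, J stands at 50.0% of the G charged, so each X is taken up at 0.465 h⁻¹, far faster than the 0.0211 h⁻¹ at which E gives X, which marks step 2 as the rate-limiting step there, with the 27.3% of J.X under the ceiling of 0.342 equiv. Left for 100 h, the dosed flask theta holds E of average age 96.0 h, or 0.881 of a decade, so its ceiling is 1.56 equiv, above one equivalent, and J.X stands at >99.9%.

The numbers were set for the occasion; the flask was simulated.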